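**Retrosynthetic overview**

- The free hydroquinone comes last, by chemoselective cleavage of two aryl acetates. The C10=C11 enone is made by cross-metathesis of a terminal alkene with 2,6-dimethylhepta-1,5-dien-3-one.
- The C1–C2 benzyl–alkenyl bond and the 2E olefin come from a one-pot zirconium-catalysed methylalumination of an (S)-homopropargylic alcohol and palladium-catalysed coupling with a benzylic bromide.
- Key step on the arene: 2,6-dimethylphenol is dearomatised by O2 to the C2v quinone and re-aromatised as the diacetate. Its symmetry is then broken by monobromination, so one xylenol methyl becomes C1 of the chain.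
- C5 (S) is set by chiral phosphoric acid-catalysed propargylboration of (2E)-3-methylhepta-2,6-dienal, made from hex-1-en-5-yne.
- No ring is constructed; the only ring is the xylenol ring, carried through from the start.

Assumption: hex-1-en-5-yne, methyl 4-methylpent-3-enoate, allenylboronic acid pinacol ester and (S)-TRIP are bought; the side chain is numbered C1 (benzylic) to C16; metal alkoxides and boron esters of a product that are only protonated in the work-up are not numbered.

**Route**

Step 1
Reactants: 1 2,6-dimethylphenol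
Product: 2 2,6-dimethyl-1,4-benzoquinone
Conditions: O2 (1 atm), Co(salen) (5 mol %), DMF, rt
Reagents that add atoms: dioxygen, O=O
Why: Cobalt–dioxygen para-oxygenation of a 2,6-dialkylphenol (Teuber-type phenol-to-quinone oxidation) dearomatises the feedstock to the C2v quinone and installs the second oxygen of the future hydroquinone, with DMF and the blocked ortho positions suppressing diphenoquinone coupling.

Step 2
Reactants: 2 2,6-dimethyl-1,4-benzoquinone
Product: 3 2,6-dimethyl-1,4-phenylene diacetate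
Conditions: Zn dust, Ac2O, NaOAc (cat.), 60 °C
Reagents that add atoms: acetic anhydride, CC(=O)OC(C)=O
Why: Reductive acetylation (Zn reduces the quinone, Ac2O traps both phenoxides) re-aromatises the ring as a symmetric diacetate that is deactivated toward ring bromination and masked for the organometallic steps.

Step 3
Reactants: 3 2,6-dimethyl-1,4-phenylene diacetate
Product: 4 2-(bromomethyl)-6-methyl-1,4-phenylene diacetate
Conditions: NBS (0.95 equiv), AIBN (5 mol %), PhCF3, 85 °C
Reagents that add atoms: N-bromosuccinimide, O=C1CCC(=O)N1Br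
Why: Wohl–Ziegler radical bromination of one of the two homotopic benzylic methyl groups breaks the symmetry and turns a xylenol methyl into C1 of the side chain, with sub-stoichiometric NBS limiting dibromide and unreacted 3 being recycled.

Step 4
Reactants: 5 hex-1-en-5-yne
Product: 8 (2E)-3-methylhepta-2,6-dien-1-ol, via alkenyldimethylalane 6 (not isolated), via lithium alkenylalanate 7 (not isolated)
Conditions: AlMe3 (2.5 equiv), Cp2ZrCl2 (10 mol %), H2O (1 equiv), CH2Cl2, −20 °C; evaporate; n-BuLi, THF/hexane, −78 → 0 °C; (CH2O)n, rt; cold 1 M HCl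
Reagents that add atoms: trimethylaluminium, C[Al](C)C; paraformaldehyde (formaldehyde), C=O
Why: Negishi zirconium-catalysed syn-methylalumination of the terminal alkyne (the alkene is untouched at −20 °C) gives the (E)-2-methylalkenylalane, whose ate complex is hydroxymethylated with retention, fixing the later 6E olefin.

Step 5
Reactants: 8 (2E)-3-methylhepta-2,6-dien-1-ol
Product: 9 (2E)-3-methylhepta-2,6-dienal
Conditions: [Cu(MeCN)4]OTf (5 mol %), 2,2'-bipyridine (5 mol %), TEMPO (5 mol %), N-methylimidazole (10 mol %), air, MeCN, rt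
Reagents that add atoms: none
Why: Copper/TEMPO aerobic alcohol oxidation (Stahl oxidation) converts the primary allylic alcohol into the enal without E/Z isomerisation or over-oxidation.

Step 6
Reactants: 9 (2E)-3-methylhepta-2,6-dienal
Product: 10 (4S,5E)-6-methyldeca-5,9-dien-1-yn-4-ol
Conditions: allenylboronic acid pinacol ester (1.5 equiv), (S)-TRIP [(S)-3,3'-bis(2,4,6-triisopropylphenyl)-1,1'-binaphthyl-2,2'-diyl hydrogen phosphate] (10 mol %), 4 Å MS, toluene, 0 °C; aq. work-up
Reagents that add atoms: allenylboronic acid pinacol ester, C=C=CB1OC(C)(C)C(C)(C)O1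
Why: Chiral phosphoric acid-catalysed propargylboration runs through a closed six-membered SE2' transition state, and (S)-TRIP is expected to give the 4S carbinol by analogy with aryl and alkenyl aldehydes (to be confirmed by Mosher analysis; the antipodal acid corrects a wrong sense), so the C5 stereocentre of the target is set here.

Step 7
Reactants: 11 methyl 4-methylpent-3-enoate
Product: 14 2,6-dimethylhepta-1,5-dien-3-one, via Weinreb amide 12 (not isolated), via magnesium hemiaminal adduct 13 (not isolated)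
Conditions: MeNHOMe·HCl (1.5 equiv), i-PrMgCl (3 equiv), THF, −20 °C; then CH2=C(CH3)MgBr (2 equiv), −20 → 0 °C; inverse quench into cold 1 M HCl
Reagents that add atoms: isopropenylmagnesium bromide, C=C(C)[Mg]Br
Why: Weinreb ketone synthesis in one pot: the amide formed in situ from the ester adds the Grignard reagent once to give a stable magnesium chelate that releases the ketone only on the cold acidic quench, which also avoids conjugation of the β,γ-double bond.

Step 8
Reactants: 10 (4S,5E)-6-methyldeca-5,9-dien-1-yn-4-ol; 4 2-(bromomethyl)-6-methyl-1,4-phenylene diacetate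
Product: 16 2-[(2E,5S,6E)-5-hydroxy-3,7-dimethylundeca-2,6,10-trien-1-yl]-6-methyl-1,4-phenylene diacetate, via O-aluminated alkenylalane 15 (not isolated)
Conditions: AlMe3 (4 equiv), Cp2ZrCl2 (20 mol %), H2O (1.5 equiv), CH2Cl2, −20 → 0 °C; evaporate excess AlMe3; THF; 4 (1.1 equiv), Pd(PPh3)4 (5 mol %), 0 °C → rt; sat. aq. NH4Cl
Reagents that add atoms: trimethylaluminium, C[Al](C)C
Why: Negishi syn-carboalumination of the alkyne (the hydroxyl carried as its aluminium alkoxide) followed by palladium-catalysed alkenylalane–benzyl bromide cross-coupling with retention forms the C1–C2 bond and the 2E olefin in one pot without touching the carbinol stereocentre.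

Step 9
Reactants: 16 2-[(2E,5S,6E)-5-hydroxy-3,7-dimethylundeca-2,6,10-trien-1-yl]-6-methyl-1,4-phenylene diacetate
Product: 17 (2E,5S,6E)-1-(2,5-diacetoxy-3-methylphenyl)-3,7-dimethylundeca-2,6,10-trien-5-yl acetate
Conditions: Ac2O, pyridine, DMAP (5 mol %), CH2Cl2, 0 °C → rt
Reagents that add atoms: acetic anhydride, CC(=O)OC(C)=O
Why: DMAP-catalysed O-acylation of the secondary allylic alcohol does not touch the C5–O bond, so the acetate of the target is installed with retention and any acetyl scrambling from step 8 is healed.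

Step 10
Reactants: 17 (2E,5S,6E)-1-(2,5-diacetoxy-3-methylphenyl)-3,7-dimethylundeca-2,6,10-trien-5-yl acetate; 14 2,6-dimethylhepta-1,5-dien-3-one
Product: 18 (2E,5S,6E,10E)-1-(2,5-diacetoxy-3-methylphenyl)-3,7,11,15-tetramethyl-12-oxohexadeca-2,6,10,14-tetraen-5-yl acetate
Conditions: 14 (4 equiv), RuCl2(H2IMes)(=CH-C6H4-2-OiPr) (second-generation Hoveyda–Grubbs catalyst, 2 × 5 mol %), 1,4-benzoquinone (10 mol %), CH2Cl2, 40 °C, Ar sparge
Reagents that add atoms: none
Why: Olefin cross-metathesis between the only monosubstituted alkene of 17 and the slowly homodimerising 1,1-disubstituted isopropenyl ketone gives the trisubstituted enone as the favoured E isomer, the trisubstituted olefins and esters being inert and benzoquinone suppressing ruthenium-hydride isomerisation.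

Step 11
Reactants: 18 (2E,5S,6E,10E)-1-(2,5-diacetoxy-3-methylphenyl)-3,7,11,15-tetramethyl-12-oxohexadeca-2,6,10,14-tetraen-5-yl acetate
Product: 19 (2E,5S,6E,10E)-1-(2,5-dihydroxy-3-methylphenyl)-3,7,11,15-tetramethyl-12-oxohexadeca-2,6,10,14-tetraen-5-yl acetate
Conditions: NH4OAc (10 equiv), MeOH/H2O (4:1), degassed, Ar, rt → 40 °C
Reagents that add atoms: none
Why: Chemoselective ammonolysis: aryl acetates (phenoxide leaving groups) are cleaved by the ammonia/acetate buffer far faster than the hindered secondary alkyl acetate, and the near-neutral medium leaves the β,γ-unsaturated ketone and the C5 stereocentre untouched.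

**Compound list**

1 | 2,6-dimethylphenol | Cc1cccc(C)c1O | starting material
2 | 2,6-dimethyl-1,4-benzoquinone | CC1=CC(=O)C=C(C)C1=O | intermediate
3 | 2,6-dimethyl-1,4-phenylene diacetate | CC(=O)Oc1cc(C)c(OC(C)=O)c(C)c1 | intermediate
4 | 2-(bromomethyl)-6-methyl-1,4-phenylene diacetate | CC(=O)Oc1cc(C)c(OC(C)=O)c(CBr)c1 | intermediate
5 | hex-1-en-5-yne | C=CCCC#C | starting material
6 | dimethyl[(1E)-2-methylhexa-1,5-dien-1-yl]alane | C[Al](C)/C=C(\C)CCC=C | intermediate
7 | lithium butyldimethyl[(1E)-2-methylhexa-1,5-dien-1-yl]alanate | [Li+].CCCC[Al-](C)(C)/C=C(\C)CCC=C | intermediate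
8 | (2E)-3-methylhepta-2,6-dien-1-ol | OC/C=C(\C)CCC=C | intermediate
9 | (2E)-3-methylhepta-2,6-dienal | O=C/C=C(\C)CCC=C | intermediate
10 | (4S,5E)-6-methyldeca-5,9-dien-1-yn-4-ol | O[C@H](/C=C(\C)CCC=C)CC#C | intermediate
11 | methyl 4-methylpent-3-enoate | COC(=O)CC=C(C)C | starting material
12 | N-methoxy-N,4-dimethylpent-3-enamide | CON(C)C(=O)CC=C(C)C | intermediate
13 | bromomagnesium 3-[methoxy(methyl)amino]-2,6-dimethylhepta-1,5-dien-3-olate | C=C(C)C(O[Mg]Br)(CC=C(C)C)N(C)OC | intermediate
14 | 2,6-dimethylhepta-1,5-dien-3-one | C=C(C)C(=O)CC=C(C)C | intermediate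
15 | [(1E,4S,5E)-4-[(dimethylalumanyl)oxy]-2,6-dimethyldeca-1,5,9-trien-1-yl]dimethylalane | C[Al](C)O[C@H](/C=C(\C)CCC=C)C/C(C)=C/[Al](C)C | intermediate
16 | 2-[(2E,5S,6E)-5-hydroxy-3,7-dimethylundeca-2,6,10-trien-1-yl]-6-methyl-1,4-phenylene diacetate | CC(=O)Oc1cc(C)c(OC(C)=O)c(C/C=C(\C)C[C@H](O)/C=C(\C)CCC=C)c1 | intermediate
17 | (2E,5S,6E)-1-(2,5-diacetoxy-3-methylphenyl)-3,7-dimethylundeca-2,6,10-trien-5-yl acetate | CC(=O)Oc1cc(C)c(OC(C)=O)c(C/C=C(\C)C[C@H](OC(C)=O)/C=C(\C)CCC=C)c1 | intermediate
18 | (2E,5S,6E,10E)-1-(2,5-diacetoxy-3-methylphenyl)-3,7,11,15-tetramethyl-12-oxohexadeca-2,6,10,14-tetraen-5-yl acetate | CC(=O)Oc1cc(C)c(OC(C)=O)c(C/C=C(\C)C[C@H](OC(C)=O)/C=C(\C)CC/C=C(\C)C(=O)CC=C(C)C)c1 | intermediate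
19 | (2E,5S,6E,10E)-1-(2,5-dihydroxy-3-methylphenyl)-3,7,11,15-tetramethyl-12-oxohexadeca-2,6,10,14-tetraen-5-yl acetate (CNP0186948.1) | CC(=O)O[C@H](/C=C(\C)CC/C=C(\C)C(=O)CC=C(C)C)C/C(C)=C/Cc1cc(O)cc(C)c1O | target

**Step count and risks**

Total: 11 steps. Longest linear sequence: 7 steps (5 → 19 through steps 4, 5, 6, 8, 9, 10 and 11; the arene branch 1 → 19 through steps 1, 2, 3, 8, 9, 10 and 11 is equally long).

The three steps most likely to fail are step 10, step 11 and step 8.

For step 10, the isopropenyl ketone may be too sluggish a metathesis partner, or its β,γ-olefin may isomerise. The fallback sets out from 17 and builds the ketone in two stages. Cross-metathesis with methacrolein (10 equiv, same ruthenium catalyst), a much better-behaved 1,1-disubstituted partner, gives the enal (2E,5S,6E,10E)-1-(2,5-diacetoxy-3-methylphenyl)-3,7,11-trimethyl-12-oxododeca-2,6,10-trien-5-yl acetate F3. Allylboration with the tertiary boronate 4,4,5,5-tetramethyl-2-(2-methylbut-3-en-2-yl)-1,3,2-dioxaborolane (γ-attack through a closed transition state delivers the linear prenyl group; esters are tolerated) gives (2E,5S,6E,10E)-1-(2,5-diacetoxy-3-methylphenyl)-12-hydroxy-3,7,11,15-tetramethylhexadeca-2,6,10,14-tetraen-5-yl acetate F4 as a mixture of C12 epimers. Dess–Martin periodinane buffered with NaHCO3 oxidises F4 and comes back to the route at 18.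

For step 11, the hindered aryl acetate between the methyl group and the chain may be cleaved too slowly for clean discrimination from the C5 acetate. The fallback sets out from 16 and uses the quinone as the masked hydroquinone. K2CO3 in MeOH under Ar removes both aryl acetates before any alkyl acetate or ketone is present, giving 2-[(2E,5S,6E)-5-hydroxy-3,7-dimethylundeca-2,6,10-trien-1-yl]-6-methylbenzene-1,4-diol F5. Ag2O in Et2O oxidises it to 2-[(2E,5S,6E)-5-hydroxy-3,7-dimethylundeca-2,6,10-trien-1-yl]-6-methyl-1,4-benzoquinone F6. Acetylation (Ac2O, pyridine, 0 °C) gives (2E,5S,6E)-3,7-dimethyl-1-(5-methyl-3,6-dioxocyclohexa-1,4-dien-1-yl)undeca-2,6,10-trien-5-yl acetate F7. Cross-metathesis with 14 under the step 10 conditions gives (2E,5S,6E,10E)-3,7,11,15-tetramethyl-1-(5-methyl-3,6-dioxocyclohexa-1,4-dien-1-yl)-12-oxohexadeca-2,6,10,14-tetraen-5-yl acetate F8. Na2S2O4 in EtOAc/H2O reduces the quinone and comes back to the route at 19.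

For step 8, residual methylaluminium species may attack the aryl acetates or transfer methyl to the benzylic bromide. The fallback sets out from 10 and reverses the polarity of the coupling. The same methylalumination is quenched with I2 to isolate the vinyl iodide (1E,4S,5E)-1-iodo-2,6-dimethyldeca-1,5,9-trien-4-ol F1. Bromide 4 is converted with Zn dust and LiCl in THF into (2,5-diacetoxy-3-methylbenzyl)zinc bromide F2. Negishi coupling of F1 with F2 (Pd(OAc)2, SPhos, THF, slow addition; the organozinc tolerates the free hydroxyl and the aryl esters) comes back to the route at 16.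

**Further compounds**

F1 | step 8 | (1E,4S,5E)-1-iodo-2,6-dimethyldeca-1,5,9-trien-4-ol | I/C=C(\C)C[C@H](O)/C=C(\C)CCC=C
F2 | step 8 | (2,5-diacetoxy-3-methylbenzyl)zinc bromide | CC(=O)Oc1cc(C)c(OC(C)=O)c(C[Zn]Br)c1
F3 | step 10 | (2E,5S,6E,10E)-1-(2,5-diacetoxy-3-methylphenyl)-3,7,11-trimethyl-12-oxododeca-2,6,10-trien-5-yl acetate | CC(=O)Oc1cc(C)c(OC(C)=O)c(C/C=C(\C)C[C@H](OC(C)=O)/C=C(\C)CC/C=C(\C)C=O)c1
F4 | step 10 | (2E,5S,6E,10E)-1-(2,5-diacetoxy-3-methylphenyl)-12-hydroxy-3,7,11,15-tetramethylhexadeca-2,6,10,14-tetraen-5-yl acetate (C12 epimers) | CC(=O)Oc1cc(C)c(OC(C)=O)c(C/C=C(\C)C[C@H](OC(C)=O)/C=C(\C)CC/C=C(\C)C(O)CC=C(C)C)c1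
F5 | step 11 | 2-[(2E,5S,6E)-5-hydroxy-3,7-dimethylundeca-2,6,10-trien-1-yl]-6-methylbenzene-1,4-diol | Cc1cc(O)cc(C/C=C(\C)C[C@H](O)/C=C(\C)CCC=C)c1O
F6 | step 11 | 2-[(2E,5S,6E)-5-hydroxy-3,7-dimethylundeca-2,6,10-trien-1-yl]-6-methyl-1,4-benzoquinone | CC1=CC(=O)C=C(C/C=C(\C)C[C@H](O)/C=C(\C)CCC=C)C1=O
F7 | step 11 | (2E,5S,6E)-3,7-dimethyl-1-(5-methyl-3,6-dioxocyclohexa-1,4-dien-1-yl)undeca-2,6,10-trien-5-yl acetate | CC1=CC(=O)C=C(C/C=C(\C)C[C@H](OC(C)=O)/C=C(\C)CCC=C)C1=O
F8 | step 11 | (2E,5S,6E,10E)-3,7,11,15-tetramethyl-1-(5-methyl-3,6-dioxocyclohexa-1,4-dien-1-yl)-12-oxohexadeca-2,6,10,14-tetraen-5-yl acetate | CC1=CC(=O)C=C(C/C=C(\C)C[C@H](OC(C)=O)/C=C(\C)CC/C=C(\C)C(=O)CC=C(C)C)C1=O
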